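All runs were computed with made-up constants, and the scatter is random.

At early times and after, the oak and elm runs lose more free monomer than they put into chains: at 12.0 min oak holds 43% free and 30% in chains.

the same everywhere: free monomer 0.53 M; initiator 7.4 mM; impurity 2.5 mM
- oak: transfer agent 0.011 M; temperature 105 °C; run made earlier
- elm: transfer agent 0.024 M; temperature 122 °C; run made earlier
- dawn: transfer agent 0.0159 M; temperature 110 °C; time 20 min
- summer: transfer agent 0.0159 M; temperature 135 °C; time 20 min

| run | time / min | monomer in chains / % | free monomer / % |
|---|---|---|---|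
| oak | 2.00 | 4 | 90 |
| oak | 4.00 | 12 | 77 |
| oak | 6.00 | 13 | 67 |
| oak | 8.00 | 20 | 58 |
| oak | 10.0 | 26 | 50 |
| oak | 12.0 | 30 | 43 |
| elm | 0.500 | 5 | 90 |
| elm | 1.33 | 6 | 77 |
| elm | 2.00 | 9 | 65 |
| elm | 3.00 | 16 | 51 |
| elm | 6.00 | 25 | 26 |

(standard deviation of a reading: 1.5 percentage points)

1. which flask leads in amount of monomer in chains, in percent of the free monomer charged ("all alike" within 1.5 percentage points) (dawn / summer / all alike)
2. how much monomer in chains is there at the end, in percent of the free monomer charged: dawn
3. how much monomer in chains is there at the end, in percent of the free monomer charged: summer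

Impurity is the smaller charge, the limiting reagent if it destroys initiator one for one. This is our guess, and the runs cannot test it. The balance then leaves a working initiator, W, the initiator charge minus the impurity charge:

W = 4.90 mM

Oak and elm have this same W, so we carry their readings to dawn and summer with no correction for initiator.

Let s be monomer in chains over free monomer consumed, and k the first-order loss of free monomer. As readings:

s(oak) = 0.526, s(elm) = 0.338

k(oak) = 0.0703 min⁻¹, k(elm) = 0.225 min⁻¹

Interpolating ln k in temperature gives k(dawn) = 0.0989 min⁻¹, so dawn consumes 86.2%.

From below, we take the colder, shorter runs, assuming chains do not shrink. From above, we take oak's share at 12.0 min, the higher of the two we read, and assume that dawn and summer do not exceed it by their end; this is a guess and not a proven ceiling: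

dawn: 30% to 45.4%

summer: 25% to 52.6%

The brackets overlap, so we name no leader. The forecast, inside both, gives 37% for dawn and 32% for summer, "with summer quite uncertain", and names dawn.

The flasks give 43.0% for dawn and 44.1% for summer, inside both brackets: all alike.

    free monomer ⇌ dormant form (K = 4.40, k = 0.0530 min⁻¹, Ea = 113 kJ mol⁻¹, ΔH = −4.00 kJ mol⁻¹)
    living end + transfer agent → dead chain (kL = 0.190 M⁻¹ min⁻¹, Ea = 64.0 kJ mol⁻¹)
    free monomer + living end → monomer in chains + living end, rate k3*[living end]*[free monomer] (k = 11.0 M⁻¹ min⁻¹, Ea = 49.0 kJ mol⁻¹)
    free monomer + initiator → living end + monomer in chains (k = 1.80 M⁻¹ min⁻¹, Ea = 76.0 kJ mol⁻¹)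
    initiator + impurity → spent initiator (k = 3400 M⁻¹ min⁻¹, Ea = 68.0 kJ mol⁻¹)
    (constants at 110 °C)

In dawn at 20.0 min, living end and dead chain add up to 4.90 mM, matching W. A second flask, dawn with 0.0044 M of initiator, has W = 1.90 mM; its two forms add up to 1.90 mM, and monomer in chains reaches 21.1%. In dawn, free monomer relaxes with the dormant form, its resting state, at a half-life of 10.7 min, quicker than the 13 min of the chain step at 6.60 min. At 20.0 min, the forward use of free monomer into chains over that into dormant form is 0.96, with 40.8% standing as dormant form.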